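**Strategy**

Everything rests on cutting ring C at O1–C8a, C4–C4a and O1–C2. In ring A, O1 (on C8a) and the acyl carbon C4 (on C4a) sit on neighbouring carbons, with O5 beside C4a; this is the pattern an aryne leaves when it inserts into the C–O bond of a carboxylic acid. In one operation the 3,5-dibenzyloxybenzyne released by CsF from silyl triflate 8 (trimethylsilyl group between the triflate and a benzyloxy group) takes up ring B propiolic acid 14, and the ortho-hydroxyaryl ynone so formed closes ring C to flavone 17. The benzyloxy group next to the aryne bond fixes the orientation. O8 and the C3 hydroxyl follow afterwards.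

Key step: step 7

Remark: the target has no stereocentre, so no stereocontrol is needed; flavone numbering (O1, C2 to C8a, primed locants for ring B) is used throughout.

**Route**

Step 1
Reactants: 1 3,5-bis(benzyloxy)phenol
Product: 2 3,5-bis(benzyloxy)phenyl N-isopropylcarbamate
Conditions: i-PrNCO, Et3N (cat.), CH2Cl2, rt
Reagents that add atoms: isopropyl isocyanate, CC(C)N=C=O
Why: Amine-catalysed addition of the phenol to the isocyanate (carbamoylation) should give the N-monoalkyl carbamate, which is a strong ortho-directing group and, unlike a dialkyl carbamate, can later be removed with mild base.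

Step 2
Reactants: 2 3,5-bis(benzyloxy)phenyl N-isopropylcarbamate
Product: 6 3,5-bis(benzyloxy)-2-(trimethylsilyl)phenyl N-isopropylcarbamate, via N-TBS carbamate 3 (not isolated), via aryllithium 4 (not isolated), via N-TBS ortho-TMS carbamate 5 (not isolated)
Conditions: TBSOTf, TMEDA, Et2O, 0 °C to rt; n-BuLi (2 equiv), TMEDA, −78 °C; TMSCl, −78 °C to rt; aq. NaHSO4
Reagents that add atoms: chlorotrimethylsilane, C[Si](C)(C)Cl
Why: In situ N-silylation masks the N–H, the carbamate then directs ortho-lithiation (directed ortho-metalation) to the carbon between itself and a benzyloxy group, the two such sites being equivalent, TMSCl traps the aryllithium, and the acidic work-up removes the N-silyl group.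

Step 3
Reactants: 6 3,5-bis(benzyloxy)-2-(trimethylsilyl)phenyl N-isopropylcarbamate
Product: 8 3,5-bis(benzyloxy)-2-(trimethylsilyl)phenyl trifluoromethanesulfonate, via silyl phenol 7 (not isolated)
Conditions: DBU, Et2NH, MeCN, 40 °C; then PhNTf2, rt
Reagents that add atoms: N-phenylbis(trifluoromethanesulfonimide), O=S(=O)(N(c1ccccc1)S(=O)(=O)C(F)(F)F)C(F)(F)F
Why: DBU removes the carbamate N–H proton, E1cB loss of isopropyl isocyanate (captured by Et2NH as a urea) frees the phenoxide, and PhNTf2 sulfonylates it in the same flask, so the protodesilylation-prone ortho-silyl phenol is never handled.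

Step 4
Reactants: 9 3-hydroxy-4,5-dimethoxybenzaldehyde
Product: 10 3-(benzyloxy)-4,5-dimethoxybenzaldehyde
Conditions: BnBr, K2CO3, DMF, rt
Reagents that add atoms: benzyl bromide, BrCc1ccccc1
Why: Williamson etherification of the only phenol is routine and leaves the aldehyde untouched.

Step 5
Reactants: 10 3-(benzyloxy)-4,5-dimethoxybenzaldehyde
Product: 11 1-(benzyloxy)-5-ethynyl-2,3-dimethoxybenzene
Conditions: dimethyl (1-diazo-2-oxopropyl)phosphonate, K2CO3, MeOH, rt
Reagents that add atoms: dimethyl (1-diazo-2-oxopropyl)phosphonate, COP(=O)(OC)C(=[N+]=[N-])C(C)=O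
Why: Seyferth–Gilbert homologation in its Ohira–Bestmann form should convert the non-enolisable aryl aldehyde into the terminal alkyne under mild carbonate/methanol conditions that the ethers tolerate.

Step 6
Reactants: 11 1-(benzyloxy)-5-ethynyl-2,3-dimethoxybenzene; 12 carbon dioxide
Product: 14 3-[3-(benzyloxy)-4,5-dimethoxyphenyl]prop-2-ynoic acid, via lithium acetylide 13 (not isolated)
Conditions: n-BuLi (1.05 equiv), THF, −78 °C; CO2 (dry gas), −78 °C to rt; 1 M HCl
Reagents that add atoms: carbon dioxide (12), O=C=O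
Why: The alkyne C–H is by far the most acidic site, so n-BuLi should give the lithium acetylide cleanly at low temperature, and carboxylation followed by acidification delivers the arylpropiolic acid.

Step 7
Reactants: 8 3,5-bis(benzyloxy)-2-(trimethylsilyl)phenyl trifluoromethanesulfonate; 14 3-[3-(benzyloxy)-4,5-dimethoxyphenyl]prop-2-ynoic acid
Product: 17 5,7-bis(benzyloxy)-2-[3-(benzyloxy)-4,5-dimethoxyphenyl]-4H-chromen-4-one, via aryne 15 (not isolated), via hydroxyaryl ynone 16 (not isolated)
Conditions: 8 (1.3 equiv), CsF (4 equiv), THF, 125 °C, sealed tube; then Et2NH, EtOH, 50 °C only if open ynone 16 remains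
Reagents that add atoms: none
Why: Fluoride removes the trimethylsilyl group of 8 and triflate leaves, giving aryne 15; the carboxylate of 14 adds to the aryne carbon remote from the flanking benzyloxy group (forming O1–C8a), the aryl anion thus placed next to that benzyloxy group attacks its own ester carbonyl through a four-membered alkoxide (forming C4a–C4), and ring opening releases the phenoxide of ynone 16. The closest known reaction type is this same fluoride-triggered aryne insertion into the C–O bond of carboxylic acids to give ortho-hydroxyaryl ketones, which with alkynoic acids runs on to chromones. Ring C closes by 6-endo-dig oxa-Michael addition of the phenoxide to the ynone β-carbon (forming O1–C2), and the C3 vinyl anion takes the proton that the acid brought in. No stereocentre is created. The selectivity needed is the sense of addition to the unsymmetrical aryne, secured by the inductive pull and ring distortion of the benzyloxy group beside the triple bond, which makes the far carbon the electrophilic one and stabilises the anion next to oxygen; a C8 oxygen would flank the other aryne carbon and erase this bias, which is why it is introduced later. 6-endo over 5-exo closure is favoured in the aprotic medium and can be enforced by Et2NH through the β-enaminone if open ynone is left.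

Step 8
Reactants: 17 5,7-bis(benzyloxy)-2-[3-(benzyloxy)-4,5-dimethoxyphenyl]-4H-chromen-4-one
Product: 18 7-(benzyloxy)-2-[3-(benzyloxy)-4,5-dimethoxyphenyl]-5-hydroxy-4H-chromen-4-one
Conditions: BCl3 (1.1 equiv), CH2Cl2, −78 °C; H2O
Reagents that add atoms: none
Why: BCl3 binds in the pocket formed by C4=O and O5 and cleaves the peri benzyl ether through this chelate (chelation-assisted Lewis acid ether cleavage), while the near-stoichiometric charge and low temperature should spare the benzyl ethers at O7 and O3' and the methyl ethers.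

Step 9
Reactants: 18 7-(benzyloxy)-2-[3-(benzyloxy)-4,5-dimethoxyphenyl]-5-hydroxy-4H-chromen-4-one
Product: 20 7-(benzyloxy)-2-[3-(benzyloxy)-4,5-dimethoxyphenyl]-5,8-dihydroxy-4H-chromen-4-one, via aryl sulfate 19 (not isolated)
Conditions: K2S2O8, aq. KOH, pyridine, 0 °C to rt; then 2 M HCl, 80 °C, N2
Reagents that add atoms: K2S2O8 (potassium peroxodisulfate), [K+].[K+].[O-]S(=O)(=O)OOS(=O)(=O)[O-]
Why: In the Elbs persulfate oxidation the 5-phenoxide is attacked by peroxodisulfate at its para carbon C8, and acid hydrolysis of the aryl sulfate should give the 5,8-diol, the established behaviour of 5-hydroxy-7-alkoxyflavones.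

Step 10
Reactants: 20 7-(benzyloxy)-2-[3-(benzyloxy)-4,5-dimethoxyphenyl]-5,8-dihydroxy-4H-chromen-4-one
Product: 21 7-(benzyloxy)-2-[3-(benzyloxy)-4,5-dimethoxyphenyl]-5-hydroxy-8-methoxy-4H-chromen-4-one
Conditions: MeI (1.05 equiv), K2CO3, acetone, 40 °C, N2
Reagents that add atoms: iodomethane, CI
Why: The 5-OH is tied up in a hydrogen bond to C4=O and is far less nucleophilic than the free 8-OH, so one equivalent of MeI under Williamson conditions should methylate O8 only.

Step 11
Reactants: 21 7-(benzyloxy)-2-[3-(benzyloxy)-4,5-dimethoxyphenyl]-5-hydroxy-8-methoxy-4H-chromen-4-one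
Product: 22 5,7-bis(benzyloxy)-2-[3-(benzyloxy)-4,5-dimethoxyphenyl]-8-methoxy-4H-chromen-4-one
Conditions: BnBr, K2CO3, n-Bu4NI (cat.), DMF, 70 °C
Reagents that add atoms: benzyl bromide, BrCc1ccccc1
Why: Under more forcing Williamson conditions the chelated 5-OH is benzylated, which removes the acidic proton before the lithiation and keeps all protecting groups of one kind for the last step.

Step 12
Reactants: 22 5,7-bis(benzyloxy)-2-[3-(benzyloxy)-4,5-dimethoxyphenyl]-8-methoxy-4H-chromen-4-one
Product: 25 5,7-bis(benzyloxy)-2-[3-(benzyloxy)-4,5-dimethoxyphenyl]-3-hydroxy-8-methoxy-4H-chromen-4-one, via 3-lithioflavone 23 (not isolated), via boronate 24 (not isolated)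
Conditions: LiN(i-Pr)2 (LDA), THF, −78 °C; B(OMe)3, −78 to 0 °C; AcOH, 30% H2O2, 0 °C to rt
Reagents that add atoms: hydrogen peroxide, OO
Why: LDA removes the C3–H of the flavone (vinylic lithiation directed by the C4 carbonyl), B(OMe)3 converts the 3-lithioflavone into the boronate, and H2O2 in acetic acid oxidises the C–B bond to C–OH (borylation/oxidation).

Step 13
Reactants: 25 5,7-bis(benzyloxy)-2-[3-(benzyloxy)-4,5-dimethoxyphenyl]-3-hydroxy-8-methoxy-4H-chromen-4-one
Product: 26 3,5,7-trihydroxy-2-(3-hydroxy-4,5-dimethoxyphenyl)-8-methoxy-4H-chromen-4-one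
Conditions: H2 (1 atm), 10% Pd/C, THF/MeOH, rt
Reagents that add atoms: none
Why: Hydrogenolysis over Pd/C should cleave the three benzyl ethers at once, while the methyl ethers and, at atmospheric pressure and room temperature, the C2=C3 bond of the flavonol are retained.

**Compound list**

1 | 3,5-bis(benzyloxy)phenol | Oc1cc(OCc2ccccc2)cc(OCc2ccccc2)c1 | starting material
2 | 3,5-bis(benzyloxy)phenyl N-isopropylcarbamate | CC(C)NC(=O)Oc1cc(OCc2ccccc2)cc(OCc2ccccc2)c1 | intermediate
3 | 3,5-bis(benzyloxy)phenyl N-(tert-butyldimethylsilyl)-N-isopropylcarbamate | CC(C)N(C(=O)Oc1cc(OCc2ccccc2)cc(OCc2ccccc2)c1)[Si](C)(C)C(C)(C)C | intermediate (not isolated)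
4 | 2-lithio derivative of 3 (lithium between the carbamate and a benzyloxy group) | CC(C)N(C(=O)Oc1cc(OCc2ccccc2)cc(OCc2ccccc2)c1[Li])[Si](C)(C)C(C)(C)C | intermediate (not isolated)
5 | 3,5-bis(benzyloxy)-2-(trimethylsilyl)phenyl N-(tert-butyldimethylsilyl)-N-isopropylcarbamate | CC(C)N(C(=O)Oc1cc(OCc2ccccc2)cc(OCc2ccccc2)c1[Si](C)(C)C)[Si](C)(C)C(C)(C)C | intermediate (not isolated)
6 | 3,5-bis(benzyloxy)-2-(trimethylsilyl)phenyl N-isopropylcarbamate | CC(C)NC(=O)Oc1cc(OCc2ccccc2)cc(OCc2ccccc2)c1[Si](C)(C)C | intermediate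
7 | 3,5-bis(benzyloxy)-2-(trimethylsilyl)phenol | C[Si](C)(C)c1c(O)cc(OCc2ccccc2)cc1OCc1ccccc1 | intermediate (not isolated)
8 | 3,5-bis(benzyloxy)-2-(trimethylsilyl)phenyl trifluoromethanesulfonate | C[Si](C)(C)c1c(OCc2ccccc2)cc(OCc2ccccc2)cc1OS(=O)(=O)C(F)(F)F | intermediate
9 | 3-hydroxy-4,5-dimethoxybenzaldehyde | COc1cc(C=O)cc(O)c1OC | starting material
10 | 3-(benzyloxy)-4,5-dimethoxybenzaldehyde | COc1cc(C=O)cc(OCc2ccccc2)c1OC | intermediate
11 | 1-(benzyloxy)-5-ethynyl-2,3-dimethoxybenzene | COc1cc(C#C)cc(OCc2ccccc2)c1OC | intermediate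
12 | carbon dioxide | O=C=O | starting material
13 | lithium [3-(benzyloxy)-4,5-dimethoxyphenyl]acetylide | COc1cc(C#C[Li])cc(OCc2ccccc2)c1OC | intermediate (not isolated)
14 | 3-[3-(benzyloxy)-4,5-dimethoxyphenyl]prop-2-ynoic acid | O=C(O)C#Cc1cc(OC)c(OC)c(OCc2ccccc2)c1 | intermediate
15 | 3,5-bis(benzyloxy)-1,2-didehydrobenzene (aryne) | C1#CC(OCc2ccccc2)=CC(OCc2ccccc2)=C1 | intermediate (not isolated)
16 | 1-[2,4-bis(benzyloxy)-6-hydroxyphenyl]-3-[3-(benzyloxy)-4,5-dimethoxyphenyl]prop-2-yn-1-one | COc1cc(C#CC(=O)c2c(O)cc(OCc3ccccc3)cc2OCc2ccccc2)cc(OCc2ccccc2)c1OC | intermediate (not isolated)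
17 | 5,7-bis(benzyloxy)-2-[3-(benzyloxy)-4,5-dimethoxyphenyl]-4H-chromen-4-one | COc1cc(-c2cc(=O)c3c(OCc4ccccc4)cc(OCc4ccccc4)cc3o2)cc(OCc2ccccc2)c1OC | intermediate
18 | 7-(benzyloxy)-2-[3-(benzyloxy)-4,5-dimethoxyphenyl]-5-hydroxy-4H-chromen-4-one | COc1cc(-c2cc(=O)c3c(O)cc(OCc4ccccc4)cc3o2)cc(OCc2ccccc2)c1OC | intermediate
19 | potassium 7-(benzyloxy)-2-[3-(benzyloxy)-4,5-dimethoxyphenyl]-5-hydroxy-4-oxo-4H-chromen-8-yl sulfate | COc1cc(-c2cc(=O)c3c(O)cc(OCc4ccccc4)c(OS(=O)(=O)[O-])c3o2)cc(OCc2ccccc2)c1OC.[K+] | intermediate (not isolated)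
20 | 7-(benzyloxy)-2-[3-(benzyloxy)-4,5-dimethoxyphenyl]-5,8-dihydroxy-4H-chromen-4-one | COc1cc(-c2cc(=O)c3c(O)cc(OCc4ccccc4)c(O)c3o2)cc(OCc2ccccc2)c1OC | intermediate
21 | 7-(benzyloxy)-2-[3-(benzyloxy)-4,5-dimethoxyphenyl]-5-hydroxy-8-methoxy-4H-chromen-4-one | COc1cc(-c2cc(=O)c3c(O)cc(OCc4ccccc4)c(OC)c3o2)cc(OCc2ccccc2)c1OC | intermediate
22 | 5,7-bis(benzyloxy)-2-[3-(benzyloxy)-4,5-dimethoxyphenyl]-8-methoxy-4H-chromen-4-one | COc1cc(-c2cc(=O)c3c(OCc4ccccc4)cc(OCc4ccccc4)c(OC)c3o2)cc(OCc2ccccc2)c1OC | intermediate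
23 | 3-lithio derivative of 22 | COc1cc(-c2oc3c(OC)c(OCc4ccccc4)cc(OCc4ccccc4)c3c(=O)c2[Li])cc(OCc2ccccc2)c1OC | intermediate (not isolated)
24 | dimethyl {5,7-bis(benzyloxy)-2-[3-(benzyloxy)-4,5-dimethoxyphenyl]-8-methoxy-4-oxo-4H-chromen-3-yl}boronate | COc1cc(-c2oc3c(OC)c(OCc4ccccc4)cc(OCc4ccccc4)c3c(=O)c2B(OC)OC)cc(OCc2ccccc2)c1OC | intermediate (not isolated)
25 | 5,7-bis(benzyloxy)-2-[3-(benzyloxy)-4,5-dimethoxyphenyl]-3-hydroxy-8-methoxy-4H-chromen-4-one | COc1cc(-c2oc3c(OC)c(OCc4ccccc4)cc(OCc4ccccc4)c3c(=O)c2O)cc(OCc2ccccc2)c1OC | intermediate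
26 | 3,5,7-trihydroxy-2-(3-hydroxy-4,5-dimethoxyphenyl)-8-methoxy-4H-chromen-4-one | COc1cc(-c2oc3c(OC)c(O)cc(O)c3c(=O)c2O)cc(O)c1OC | target

**Step count**

Total: 13 steps. Longest linear sequence: 10 steps (steps 1–3 and 7–13 from 1; the ring B branch, steps 4–6 and 7–13, is equally long).

**Steps most likely to fail**

First, step 7. The aryl anion may be protonated before it reaches the ester carbonyl, which ends in plain O-arylation with no acyl transfer. It may instead add to the alkyne in conjugate fashion. The propiolate may lose CO2 at the temperature needed, or the phenoxide may close 5-exo instead of 6-endo. The fallback sets out from 10 and comes back at 17 by the chalcone route. Commercial 2,4,6-trihydroxyacetophenone is benzylated twice (BnBr, 2 equiv, K2CO3, acetone, reflux; the chelated hydroxyl stays free) to give 1-[2,4-bis(benzyloxy)-6-hydroxyphenyl]ethan-1-one F1. Claisen–Schmidt condensation of F1 with 10 (KOH, EtOH, rt) should give (E)-1-[2,4-bis(benzyloxy)-6-hydroxyphenyl]-3-[3-(benzyloxy)-4,5-dimethoxyphenyl]prop-2-en-1-one F2. Oxidative cyclisation of F2 with I2 (cat.) in DMSO at 120 °C should then give 17. If the peri benzyl ether is lost in this last operation, the product is 18, which is also on the route.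

Second, step 9. The persulfate oxidation may stall at low conversion because the lipophilic phenoxide dissolves poorly in the aqueous base, and the electron-rich quinol may be oxidised further. The fallback sets out from 17 and comes back at 22, so that steps 8 to 11 are not needed. Iodination of 17 with NIS (TFA cat., MeCN, 0 °C to rt) should give 5,7-bis(benzyloxy)-2-[3-(benzyloxy)-4,5-dimethoxyphenyl]-8-iodo-4H-chromen-4-one F3. In fully O-alkylated 5,7-dioxygenated flavones the electrophile is expected at C8, since C6 lies between two benzyloxy groups. Ullmann-type etherification of F3 (CuI, 1,10-phenanthroline, Cs2CO3, MeOH, toluene, 110 °C) should then give 22.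

Third, step 12. Deprotonation at C3 may be incomplete, or the amide base may open the pyranone ring or attack a benzylic position, and the boronate may be protonated before it is oxidised. The fallback sets out from 22 and comes back at 25. Epoxidation of the C2=C3 bond with dimethyldioxirane (acetone solution, CH2Cl2, 0 °C to rt) should give the racemic, necessarily cis-fused 2,3-epoxide of 22, 3,5-bis(benzyloxy)-1a-[3-(benzyloxy)-4,5-dimethoxyphenyl]-4-methoxy-1a,7a-dihydro-7H-oxireno[2,3-b]chromen-7-one F4. Treatment of F4 with p-TsOH (cat.) in CH2Cl2 opens the epoxide at the benzylic C2 and, after loss of the C3 proton, should give flavonol 25; both stereocentres of F4 are destroyed.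

**Further compounds**

F1 | step 7 | 1-[2,4-bis(benzyloxy)-6-hydroxyphenyl]ethan-1-one | CC(=O)c1c(O)cc(OCc2ccccc2)cc1OCc1ccccc1
F2 | step 7 | (E)-1-[2,4-bis(benzyloxy)-6-hydroxyphenyl]-3-[3-(benzyloxy)-4,5-dimethoxyphenyl]prop-2-en-1-one | COc1cc(/C=C/C(=O)c2c(O)cc(OCc3ccccc3)cc2OCc2ccccc2)cc(OCc2ccccc2)c1OC
F3 | step 9 | 5,7-bis(benzyloxy)-2-[3-(benzyloxy)-4,5-dimethoxyphenyl]-8-iodo-4H-chromen-4-one | COc1cc(-c2cc(=O)c3c(OCc4ccccc4)cc(OCc4ccccc4)c(I)c3o2)cc(OCc2ccccc2)c1OC
F4 | step 12 | racemic cis-fused 2,3-epoxide of 22 (one enantiomer drawn) | COc1cc([C@]23O[C@H]2C(=O)c2c(OCc4ccccc4)cc(OCc4ccccc4)c(OC)c2O3)cc(OCc2ccccc2)c1OC
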